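**Retrosynthetic overview**

1. Numbering is germacrane: ring C1–C10; C1–C10 oxirane; C10 carries C14 (CHO); C8 and C6 carry OAc; C7 carries i‑Pr; C4 carries C15H3; C4=C5 is E. Target ⇐ 1,10‑epoxy‑14‑alcohol ⇐ tartrate‑controlled epoxidation of the C14 allylic alcohol ⇐ 6,8‑diacetate of the ten‑membered 1(10),4‑diene.
2. Feature used: ring carbon C7 lies between the two oxygenated ring carbons C6 and C8. At the 6,8‑dione level C7–H is flanked by two carbonyls and is configurationally labile, so the whole carbocycle 12 can be built with no fixed stereocentre.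
3. Key step: a ketoreductase reduces C8=O of 12 under dynamic kinetic resolution and fixes C7 and C8 together; a hydroxyl‑directed reduction then relays C8 to C6 (1,3‑anti).
4. The ten‑membered ring of 12 ⇐ ring‑closing metathesis forming C1=C10 (C2/C9 cis) ⇐ acyclic triene‑1,3‑dione ⇐ aldol union C7–C8 of dienone 4 (carboalumination–acylation of hex‑1‑en‑5‑yne) with aldehyde 8 (from monomethyl itaconate), then oxidation.
5. Order of ring formation: carbocycle (step 7), then C7/C8 (step 8), C6 (step 9), oxirane last (step 12).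

Key step: step 8

Remark: commercial monomethyl itaconate is taken as the 4‑methyl ester (free CO2H on the methylidene carbon). With C14 oxygenated, the ring‑cis C1=C10 bond (C2 and C9 on the same side) has the CIP descriptor E.

**Step 1**
Reactants: 1 hex‑1‑en‑5‑yne; 2 3‑methylbutanoyl chloride
Product: 4 (5E)‑2,6‑dimethyldeca‑5,9‑dien‑4‑one, via (E)‑dimethyl(2‑methylhexa‑1,5‑dien‑1‑yl)alane 3 (not isolated)
Conditions: Me3Al, Cp2ZrCl2 (cat.), CH2Cl2, 0 °C to rt; volatiles off; then 2, Pd(PPh3)4 (cat.), THF, 0 °C to rt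
Reagents that add atoms: trimethylaluminium, C[Al](C)C
Why: Zirconium‑catalysed syn‑methylalumination of the terminal alkyne (Negishi carboalumination; the terminal alkene reacts far more slowly) puts CH3 on C4 and Al on C5 on the same side, and palladium‑catalysed acylation of the alkenylalane proceeds with retention, so the E enone (C3 trans to C6) should result.

**Step 2**
Reactants: 5 4‑methoxy‑2‑methylidene‑4‑oxobutanoic acid (monomethyl itaconate)
Product: 6 methyl 3‑(hydroxymethyl)but‑3‑enoate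
Conditions: BH3·THF (1.1 equiv), THF, −15 to 0 °C; then H2O
Reagents that add atoms: none
Why: Borane reduces a free carboxylic acid through its acyloxyborane far faster than it attacks an ester, so with about one equivalent at low temperature only the conjugated CO2H (the future C14) should be reduced (chemoselective borane reduction of a half‑ester).

**Step 3**
Reactants: 6 methyl 3‑(hydroxymethyl)but‑3‑enoate
Product: 7 methyl 3‑({[tert‑butyl(dimethyl)silyl]oxy}methyl)but‑3‑enoate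
Conditions: TBSCl, imidazole, CH2Cl2, 0 °C
Reagents that add atoms: tert‑butyldimethylsilyl chloride, CC(C)(C)[Si](C)(C)Cl
Why: Standard silylation of a primary alcohol, run on crude 6 so that the γ‑hydroxy ester is capped before it can lactonise.

**Step 4**
Reactants: 7 methyl 3‑({[tert‑butyl(dimethyl)silyl]oxy}methyl)but‑3‑enoate
Product: 8 3‑({[tert‑butyl(dimethyl)silyl]oxy}methyl)but‑3‑enal
Conditions: DIBAL‑H (1.05 equiv), CH2Cl2, −78 °C; then H2O
Reagents that add atoms: none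
Why: DIBAL‑H partial reduction of an ester at −78 °C stops at the aluminium hemiacetal, which gives the aldehyde on hydrolysis; the β,γ‑unsaturated aldehyde is used at once without chromatography to avoid conjugation.

**Step 5**
Reactants: 4 (5E)‑2,6‑dimethyldeca‑5,9‑dien‑4‑one; 8 3‑({[tert‑butyl(dimethyl)silyl]oxy}methyl)but‑3‑enal
Product: 10 (7E)‑1‑{[tert‑butyl(dimethyl)silyl]oxy}‑4‑hydroxy‑8‑methyl‑2‑methylidene‑5‑(propan‑2‑yl)dodeca‑7,11‑dien‑6‑one (racemic mixture of diastereomers; carbinol = C8, i‑Pr carbon = C7), via lithium (5E)‑2,6‑dimethyldeca‑3,5,9‑trien‑4‑olate 9 (not isolated)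
Conditions: LDA, THF, −78 °C; then 8, −78 °C; H2O
Reagents that add atoms: none
Why: LDA removes the kinetically favoured α′ proton (C7) of the β,β‑disubstituted enone at −78 °C and the lithium enolate adds to the aldehyde faster than it deprotonates it (directed lithium aldol reaction); the configurations at C7 and C8 do not matter because step 6 removes one and makes the other labile.

**Step 6**
Reactants: 10 (7E)‑1‑{[tert‑butyl(dimethyl)silyl]oxy}‑4‑hydroxy‑8‑methyl‑2‑methylidene‑5‑(propan‑2‑yl)dodeca‑7,11‑dien‑6‑one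
Product: 11 (7E)‑1‑{[tert‑butyl(dimethyl)silyl]oxy}‑8‑methyl‑2‑methylidene‑5‑(propan‑2‑yl)dodeca‑7,11‑diene‑4,6‑dione
Conditions: Dess–Martin periodinane, pyridine, CH2Cl2, 0 °C to rt
Reagents that add atoms: none
Why: Dess–Martin oxidation converts a β‑hydroxy ketone into the 1,3‑dione without over‑oxidation, and pyridine buffering avoids acid‑promoted migration of the C10 methylidene into conjugation.

**Step 7**
Reactants: 11 (7E)‑1‑{[tert‑butyl(dimethyl)silyl]oxy}‑8‑methyl‑2‑methylidene‑5‑(propan‑2‑yl)dodeca‑7,11‑diene‑4,6‑dione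
Product: 12 (1(10)E,4E)‑14‑{[tert‑butyl(dimethyl)silyl]oxy}germacra‑1(10),4‑diene‑6,8‑dione (ten‑membered ring; C2 and C9 cis on C1=C10; C7 not fixed)
Conditions: Grubbs II (10 mol %), 1,4‑benzoquinone (cat.), PhMe, 60 °C, 1 mM, slow addition
Reagents that add atoms: none
Why: Ring‑closing olefin metathesis between the monosubstituted C1 alkene and the 1,1‑disubstituted C10 alkene (the electron‑poor trisubstituted C4=C5 enone should not engage) is driven by loss of ethylene at high dilution, and because the ring already holds the E C4=C5 bond, closure through the less strained cis arrangement of C2 and C9 should be favoured, benzoquinone suppressing Ru–H alkene migration.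

**Step 8**
Reactants: 12 (1(10)E,4E)‑14‑{[tert‑butyl(dimethyl)silyl]oxy}germacra‑1(10),4‑diene‑6,8‑dione
Product: 13 (7S,8R,1(10)E,4E)‑14‑{[tert‑butyl(dimethyl)silyl]oxy}‑8‑hydroxygermacra‑1(10),4‑dien‑6‑one
Conditions: NADPH‑dependent ketoreductase (alcohol dehydrogenase class, chosen from a panel), NADP+ (cat.), i‑PrOH, phosphate buffer pH 7.5–8, 5 % DMSO, 30 °C
Reagents that add atoms: none
Why: The ketoreductase transfers hydride from NADPH to one face of the C8 carbonyl of only that C7 epimer of 12 that fits the active site, while the other epimer racemises through the enol of the 1,3‑dione, so the step is a dynamic reductive kinetic resolution. The closest known reaction type is the ketoreductase reduction of α‑alkyl‑1,3‑diketones and α‑alkyl‑β‑keto esters to single syn or anti ketols. No ring is closed; the step turns the stereocentre‑free ten‑membered ring into one with C7 and C8 fixed. C8 (R) is set by the facial preference of the enzyme and C7 (S) by its discrimination between the two interconverting epimers, a 7,8‑syn‑selective member of the panel being chosen. The step needs chemoselectivity for the saturated C8 carbonyl over C6=O, which the conjugation of C6=O with C4=C5 (lower electrophilicity) and the choice of enzyme should secure, and it needs epimerisation at C7 to outrun reduction, which the acidity of the C–H between two carbonyls at pH 7.5–8 secures; once C8 is reduced C7 is no longer labile. A variant that instead reduced C6=O to the (6R)‑6,7‑cis ketol would converge on the same diol 14 in step 9.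

**Step 9**
Reactants: 13 (7S,8R,1(10)E,4E)‑14‑{[tert‑butyl(dimethyl)silyl]oxy}‑8‑hydroxygermacra‑1(10),4‑dien‑6‑one
Product: 14 (6R,7S,8R,1(10)E,4E)‑14‑{[tert‑butyl(dimethyl)silyl]oxy}germacra‑1(10),4‑diene‑6,8‑diol
Conditions: Me4NBH(OAc)3, MeCN/AcOH, −30 °C; then H2O
Reagents that add atoms: none
Why: In the Evans–Saksena reduction the C8 hydroxyl exchanges an acetate on boron and the alkoxyborohydride delivers hydride intramolecularly to the acid‑activated C6 carbonyl through a chair‑like six‑membered transition state, which should give the 1,3‑anti diol (6R) with 1,2‑reduction of the enone only.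

**Step 10**
Reactants: 14 (6R,7S,8R,1(10)E,4E)‑14‑{[tert‑butyl(dimethyl)silyl]oxy}germacra‑1(10),4‑diene‑6,8‑diol
Product: 15 (6R,7S,8R,1(10)E,4E)‑14‑{[tert‑butyl(dimethyl)silyl]oxy}germacra‑1(10),4‑diene‑6,8‑diyl diacetate
Conditions: Ac2O, pyridine, DMAP (cat.), CH2Cl2, rt
Reagents that add atoms: acetic anhydride, CC(=O)OC(C)=O
Why: DMAP‑catalysed acetylation esterifies both secondary hydroxyls; no stereocentre is touched.

**Step 11**
Reactants: 15 (6R,7S,8R,1(10)E,4E)‑14‑{[tert‑butyl(dimethyl)silyl]oxy}germacra‑1(10),4‑diene‑6,8‑diyl diacetate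
Product: 16 (6R,7S,8R,1(10)E,4E)‑14‑hydroxygermacra‑1(10),4‑diene‑6,8‑diyl diacetate
Conditions: HF·pyridine, pyridine, THF, 0 °C
Reagents that add atoms: none
Why: Pyridine‑buffered HF·pyridine cleaves the primary allylic TBS ether under conditions that should neither hydrolyse nor migrate the acetates, unlike basic fluoride.

**Step 12**
Reactants: 16 (6R,7S,8R,1(10)E,4E)‑14‑hydroxygermacra‑1(10),4‑diene‑6,8‑diyl diacetate
Product: 17 (1R,6R,7S,8R,10R,4E)‑1,10‑epoxy‑14‑hydroxygermacr‑4‑ene‑6,8‑diyl diacetate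
Conditions: Ti(Oi‑Pr)4 (cat.), D‑(−)‑diethyl tartrate (cat.), t‑BuOOH, 4 Å MS, CH2Cl2, −20 °C
Reagents that add atoms: tert‑butyl hydroperoxide, CC(C)(C)OO
Why: Sharpless asymmetric epoxidation acts only on the alkene of the allylic alcohol (C1=C10) and leaves C4=C5 untouched, and for this 2,3‑trans‑disubstituted allylic alcohol the D‑(−)‑tartrate catalyst should deliver oxygen to the face that gives the (1R,10R) epoxy alcohol (the 1R,10S arrangement of the target once C14 is an aldehyde), under reagent control.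

**Step 13**
Reactants: 17 (1R,6R,7S,8R,10R,4E)‑1,10‑epoxy‑14‑hydroxygermacr‑4‑ene‑6,8‑diyl diacetate
Product: 18 (1R,6R,7S,8R,10S,4E)‑1,10‑epoxy‑14‑oxogermacr‑4‑ene‑6,8‑diyl diacetate
Conditions: Dess–Martin periodinane, pyridine, CH2Cl2, 0 °C
Reagents that add atoms: none
Why: Pyridine‑buffered Dess–Martin oxidation takes the primary epoxy alcohol to the aldehyde without acid that could trigger transannular opening of the oxirane by C4=C5; C10 is quaternary, so no stereocentre can epimerise.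

**Compound list**

1 | hex‑1‑en‑5‑yne | C=CCCC#C | starting material
2 | 3‑methylbutanoyl chloride | CC(C)CC(=O)Cl | starting material
3 | (E)‑dimethyl(2‑methylhexa‑1,5‑dien‑1‑yl)alane | C=CCC/C(C)=C/[Al](C)C | intermediate
4 | (5E)‑2,6‑dimethyldeca‑5,9‑dien‑4‑one | C=CCC/C(C)=C/C(=O)CC(C)C | intermediate
5 | 4‑methoxy‑2‑methylidene‑4‑oxobutanoic acid (monomethyl itaconate) | C=C(CC(=O)OC)C(=O)O | starting material
6 | methyl 3‑(hydroxymethyl)but‑3‑enoate | C=C(CO)CC(=O)OC | intermediate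
7 | methyl 3‑({[tert‑butyl(dimethyl)silyl]oxy}methyl)but‑3‑enoate | C=C(CO[Si](C)(C)C(C)(C)C)CC(=O)OC | intermediate
8 | 3‑({[tert‑butyl(dimethyl)silyl]oxy}methyl)but‑3‑enal | C=C(CO[Si](C)(C)C(C)(C)C)CC=O | intermediate
9 | lithium (5E)‑2,6‑dimethyldeca‑3,5,9‑trien‑4‑olate | C=CCC/C(C)=C/C(O[Li])=CC(C)C | intermediate
10 | (7E)‑1‑{[tert‑butyl(dimethyl)silyl]oxy}‑4‑hydroxy‑8‑methyl‑2‑methylidene‑5‑(propan‑2‑yl)dodeca‑7,11‑dien‑6‑one (racemic diastereomers) | C=CCC/C(C)=C/C(=O)C(C(C)C)C(O)CC(=C)CO[Si](C)(C)C(C)(C)C | intermediate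
11 | (7E)‑1‑{[tert‑butyl(dimethyl)silyl]oxy}‑8‑methyl‑2‑methylidene‑5‑(propan‑2‑yl)dodeca‑7,11‑diene‑4,6‑dione | C=CCC/C(C)=C/C(=O)C(C(C)C)C(=O)CC(=C)CO[Si](C)(C)C(C)(C)C | intermediate
12 | (1(10)E,4E)‑14‑{[tert‑butyl(dimethyl)silyl]oxy}germacra‑1(10),4‑diene‑6,8‑dione | O=C1/C=C(\C)CC/C=C(/CO[Si](C)(C)C(C)(C)C)CC(=O)C1C(C)C | intermediate
13 | (7S,8R,1(10)E,4E)‑14‑{[tert‑butyl(dimethyl)silyl]oxy}‑8‑hydroxygermacra‑1(10),4‑dien‑6‑one | O=C1/C=C(\C)CC/C=C(/CO[Si](C)(C)C(C)(C)C)C[C@@H](O)[C@@H]1C(C)C | intermediate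
14 | (6R,7S,8R,1(10)E,4E)‑14‑{[tert‑butyl(dimethyl)silyl]oxy}germacra‑1(10),4‑diene‑6,8‑diol | O[C@@H]1/C=C(\C)CC/C=C(/CO[Si](C)(C)C(C)(C)C)C[C@@H](O)[C@@H]1C(C)C | intermediate
15 | (6R,7S,8R,1(10)E,4E)‑14‑{[tert‑butyl(dimethyl)silyl]oxy}germacra‑1(10),4‑diene‑6,8‑diyl diacetate | CC(=O)O[C@@H]1/C=C(\C)CC/C=C(/CO[Si](C)(C)C(C)(C)C)C[C@@H](OC(C)=O)[C@@H]1C(C)C | intermediate
16 | (6R,7S,8R,1(10)E,4E)‑14‑hydroxygermacra‑1(10),4‑diene‑6,8‑diyl diacetate | CC(=O)O[C@@H]1/C=C(\C)CC/C=C(/CO)C[C@@H](OC(C)=O)[C@@H]1C(C)C | intermediate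
17 | (1R,6R,7S,8R,10R,4E)‑1,10‑epoxy‑14‑hydroxygermacr‑4‑ene‑6,8‑diyl diacetate | CC(=O)O[C@@H]1/C=C(\C)CC[C@H]2O[C@@]2(CO)C[C@@H](OC(C)=O)[C@@H]1C(C)C | intermediate
18 | (1R,6R,7S,8R,10S,4E)‑1,10‑epoxy‑14‑oxogermacr‑4‑ene‑6,8‑diyl diacetate | CC(=O)O[C@@H]1/C=C(\C)CC[C@H]2O[C@@]2(C=O)C[C@@H](OC(C)=O)[C@@H]1C(C)C | target

**Step count**

Total steps: 13. Longest linear sequence: 12 steps (5 → 18).

**Steps most likely to fail**

Step 8. No enzyme of the panel may turn over the doubly α‑branched ring ketone, hydride may go to C6=O or to the wrong face, or epimerisation at C7 may be slower than reduction so that the reaction stalls as a simple kinetic resolution. The fallback replaces the enzymatic reduction by an auxiliary‑controlled aldol; it sets out from 8 and from alkenylalane 3 and comes back at 13. The dibutylboron enolate of commercial (4S)‑4‑benzyl‑3‑(3‑methylbutanoyl)‑1,3‑oxazolidin‑2‑one (Bu2BOTf, i‑Pr2NEt, CH2Cl2, −78 °C) adds to 8 in an Evans syn‑aldol reaction and should give (4S)‑4‑benzyl‑3‑[(2S,3R)‑5‑({[tert‑butyl(dimethyl)silyl]oxy}methyl)‑3‑hydroxy‑2‑(propan‑2‑yl)hex‑5‑enoyl]‑1,3‑oxazolidin‑2‑one F1. Transamidation (MeONHMe·HCl, AlMe3) gives (2S,3R)‑5‑({[tert‑butyl(dimethyl)silyl]oxy}methyl)‑3‑hydroxy‑N‑methoxy‑N‑methyl‑2‑(propan‑2‑yl)hex‑5‑enamide F2. Iodinolysis of 3 (I2, THF, −30 °C) gives (1E)‑1‑iodo‑2‑methylhexa‑1,5‑diene F3, whose lithium reagent (t‑BuLi, Et2O, −78 °C, in excess to take up the free hydroxyl) adds to F2 to give (4R,5S,7E)‑1‑{[tert‑butyl(dimethyl)silyl]oxy}‑4‑hydroxy‑8‑methyl‑2‑methylidene‑5‑(propan‑2‑yl)dodeca‑7,11‑dien‑6‑one F4. Ring‑closing metathesis under the conditions of step 7 then closes C1=C10 and should give 13.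

Step 7. Intermolecular metathesis (oligomers) may outrun closure of the ten‑membered ring, the 1,1‑disubstituted alkene may fail to enter the catalytic cycle, the ring may close with C2 and C9 trans, or ruthenium hydrides may move the C10 alkene into conjugation with C8=O. The fallback fixes the C1=C10 geometry before ring closure and closes the ring at C7–C8 instead; it sets out from 2 and comes back at 12.
- Nozaki–Hiyama–Kishi coupling of commercial pent‑4‑ynal with commercial [(2‑bromoprop‑2‑en‑1‑yl)oxy](tert‑butyl)dimethylsilane (CrCl2, NiCl2 cat., DMF) gives 2‑({[tert‑butyl(dimethyl)silyl]oxy}methyl)oct‑1‑en‑7‑yn‑3‑ol F5.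
- O‑Alkylation (KH, Bu3SnCH2I, THF) gives tributyl({[2‑({[tert‑butyl(dimethyl)silyl]oxy}methyl)oct‑1‑en‑7‑yn‑3‑yl]oxy}methyl)stannane F6.
- Tin–lithium exchange (n‑BuLi, 2.2 equiv, THF, −78 °C) triggers the [2,3]‑Still–Wittig shift, which for a 2‑substituted allylic ether should place the new CH2CH2OH arm cis to the chain and give (3E)‑3‑({[tert‑butyl(dimethyl)silyl]oxy}methyl)oct‑3‑en‑7‑yn‑1‑ol F7.
- TESCl/imidazole gives the triethylsilyl ether of F7, (3E)‑3‑({[tert‑butyl(dimethyl)silyl]oxy}methyl)‑1‑[(triethylsilyl)oxy]oct‑3‑en‑7‑yne F8.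
- Carboalumination–acylation with 2 as in step 1 gives (5E,9E)‑10‑({[tert‑butyl(dimethyl)silyl]oxy}methyl)‑2,6‑dimethyl‑12‑[(triethylsilyl)oxy]dodeca‑5,9‑dien‑4‑one F9.
- Kinetic silyl enol ether formation (LiHMDS, TMSCl, −78 °C) and NBS give its 3‑bromo derivative, (5E,9E)‑3‑bromo‑10‑({[tert‑butyl(dimethyl)silyl]oxy}methyl)‑2,6‑dimethyl‑12‑[(triethylsilyl)oxy]dodeca‑5,9‑dien‑4‑one F10.
- Swern oxidation, which converts the primary triethylsilyl ether directly into the aldehyde and leaves the TBS ether, gives (3E,7E)‑10‑bromo‑3‑({[tert‑butyl(dimethyl)silyl]oxy}methyl)‑7,11‑dimethyl‑9‑oxododeca‑3,7‑dienal F11.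
- SmI2 (THF, −78 °C, high dilution) forms the samarium(III) enolate at C7, which adds to C8 in a Reformatsky‑type aldol and should close the ring to 14‑{[tert‑butyl(dimethyl)silyl]oxy}‑8‑hydroxygermacra‑1(10),4‑dien‑6‑one (mixture of racemic diastereomers) F12.
- Dess–Martin oxidation as in step 6 gives 12.

Step 12. The conformational bias of the ten‑membered ring may oppose the tartrate catalyst (mismatched pair) and erode facial selectivity, turnover on the hindered ring allylic alcohol may be slow, or Lewis‑acid induced transannular opening of the oxirane by C4=C5 may set in. The fallback uses nucleophilic epoxidation of the enal in place of electrophilic epoxidation of the allylic alcohol; it sets out from 16 and comes back at 18. MnO2 (CH2Cl2) oxidises the allylic alcohol to (6R,7S,8R,1(10)E,4E)‑14‑oxogermacra‑1(10),4‑diene‑6,8‑diyl diacetate F13. Iminium‑type nucleophilic epoxidation with aqueous H2O2, catalysed by a 9‑amino‑9‑deoxy‑epi‑cinchona alkaloid salt of a chiral phosphoric acid (the catalyst‑controlled method for α‑branched enals, with the pseudoenantiomer chosen for the 1R,10S oxirane), should give 18 directly.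

**Further compounds**

F1 | step 8 | (4S)‑4‑benzyl‑3‑[(2S,3R)‑5‑({[tert‑butyl(dimethyl)silyl]oxy}methyl)‑3‑hydroxy‑2‑(propan‑2‑yl)hex‑5‑enoyl]‑1,3‑oxazolidin‑2‑one | CC(C)(C)[Si](C)(C)OCC(=C)C[C@@H](O)[C@H](C(C)C)C(=O)N1[C@@H](Cc2ccccc2)COC1=O
F2 | step 8 | (2S,3R)‑5‑({[tert‑butyl(dimethyl)silyl]oxy}methyl)‑3‑hydroxy‑N‑methoxy‑N‑methyl‑2‑(propan‑2‑yl)hex‑5‑enamide | CC(C)(C)[Si](C)(C)OCC(=C)C[C@@H](O)[C@H](C(C)C)C(=O)N(C)OC
F3 | step 8 | (1E)‑1‑iodo‑2‑methylhexa‑1,5‑diene | C=CCC/C(C)=C/I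
F4 | step 8 | (4R,5S,7E)‑1‑{[tert‑butyl(dimethyl)silyl]oxy}‑4‑hydroxy‑8‑methyl‑2‑methylidene‑5‑(propan‑2‑yl)dodeca‑7,11‑dien‑6‑one | C=CCC/C(C)=C/C(=O)[C@@H](C(C)C)[C@H](O)CC(=C)CO[Si](C)(C)C(C)(C)C
F5 | step 7 | 2‑({[tert‑butyl(dimethyl)silyl]oxy}methyl)oct‑1‑en‑7‑yn‑3‑ol | CC(C)(C)[Si](C)(C)OCC(=C)C(O)CCC#C
F6 | step 7 | tributyl({[2‑({[tert‑butyl(dimethyl)silyl]oxy}methyl)oct‑1‑en‑7‑yn‑3‑yl]oxy}methyl)stannane | CCCC[Sn](CCCC)(CCCC)COC(CCC#C)C(=C)CO[Si](C)(C)C(C)(C)C
F7 | step 7 | (3E)‑3‑({[tert‑butyl(dimethyl)silyl]oxy}methyl)oct‑3‑en‑7‑yn‑1‑ol | OCC/C(CO[Si](C)(C)C(C)(C)C)=C\CCC#C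
F8 | step 7 | (3E)‑3‑({[tert‑butyl(dimethyl)silyl]oxy}methyl)‑1‑[(triethylsilyl)oxy]oct‑3‑en‑7‑yne | CC[Si](CC)(CC)OCC/C(CO[Si](C)(C)C(C)(C)C)=C\CCC#C
F9 | step 7 | (5E,9E)‑10‑({[tert‑butyl(dimethyl)silyl]oxy}methyl)‑2,6‑dimethyl‑12‑[(triethylsilyl)oxy]dodeca‑5,9‑dien‑4‑one | CC(C)CC(=O)/C=C(\C)CC/C=C(/CO[Si](C)(C)C(C)(C)C)CCO[Si](CC)(CC)CC
F10 | step 7 | (5E,9E)‑3‑bromo‑10‑({[tert‑butyl(dimethyl)silyl]oxy}methyl)‑2,6‑dimethyl‑12‑[(triethylsilyl)oxy]dodeca‑5,9‑dien‑4‑one | CC(C)C(Br)C(=O)/C=C(\C)CC/C=C(/CO[Si](C)(C)C(C)(C)C)CCO[Si](CC)(CC)CC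
F11 | step 7 | (3E,7E)‑10‑bromo‑3‑({[tert‑butyl(dimethyl)silyl]oxy}methyl)‑7,11‑dimethyl‑9‑oxododeca‑3,7‑dienal | CC(C)C(Br)C(=O)/C=C(\C)CC/C=C(/CO[Si](C)(C)C(C)(C)C)CC=O
F12 | step 7 | 14‑{[tert‑butyl(dimethyl)silyl]oxy}‑8‑hydroxygermacra‑1(10),4‑dien‑6‑one (racemic diastereomers) | O=C1/C=C(\C)CC/C=C(/CO[Si](C)(C)C(C)(C)C)CC(O)C1C(C)C
F13 | step 12 | (6R,7S,8R,1(10)E,4E)‑14‑oxogermacra‑1(10),4‑diene‑6,8‑diyl diacetate | CC(=O)O[C@@H]1/C=C(\C)CC/C=C(/C=O)C[C@@H](OC(C)=O)[C@@H]1C(C)C
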